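## The problem

The target 22 is a linear trimer of galloyl units: rings A, B and C are joined by two aryl ester (depside) links, each running from the carbonyl carbon of one ring to the 4-oxygen of the next, para to that ring's own carboxyl carbon and flanked by two free hydroxyls. There is no stereocentre, so the task is one of regiochemistry and lability. A direct synthesis would have to acylate, twice, the most hindered of three neighbouring phenols and then keep the acyl group there. Both links are activated aryl esters: nucleophiles and alkoxides cleave them, and once a flanking phenoxide can form the acyl group can shift to the neighbouring oxygen, so no basic step is allowed once an ester and an ortho hydroxyl coexist. The enabling feature is that in rings A and B the 4-oxygen, the ester carbonyl carbon and ring carbon C5 map onto O1, C2 and C3a of a 2-arylbenzofuran, with C4 as C7a. Oxidative cleavage of the furan C2=C3 bond therefore writes the ester with its oxygen already on the correct carbon and leaves furan C3 on C5 as a carbonyl group to be exchanged for oxygen. At that stage the ring is electron-poor (acyloxy ortho, carbonyl meta), so a formyl group would be expected to lose hydrogen to peracid and end as a carboxylic acid; a methyl group on each furan C3 turns the residue into an acetyl group, for which no hydride shift exists and aryl migration is the favoured Baeyer–Villiger pathway.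

## Retrosynthesis

**22 from 21.** The last cut removes six benzyl–oxygen bonds (five aryl ethers and the ester of ring A) by hydrogenolysis. Benzyl is preferred to acetyl, methyl or silyl groups because it alone leaves under neutral, non-nucleophilic conditions, which the two depside links and their flanking phenols demand. Precursor 21 has only two free phenols and is lipophilic and chromatographable. The forward step must run in an aprotic neutral solvent.

**21 from 20 from 19.** The C5–O bonds of rings A and B are traced back to C5–acetyl bonds: acetate cleavage of 20, then Baeyer–Villiger oxidation of diketone 19. A formyl group at C5 would be shorter to reach but is rejected for the hydrogen-shift reason above; a methyl ketone leaves aryl migration as the productive pathway. The cost is that two aryl acetates must be removed beside two aryl aroates. This is asked of an acid-catalysed methanolysis, which favours the small acetyl group over a conjugated, ortho-flanked aroyl group and never generates a phenoxide.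

**19 from 17 (key disconnection).** In 19 each depside carbonyl carbon and the acetyl carbon on the neighbouring ring carbon are reconnected as C2=C3 of a furan, which leads to bis-benzofuran 17. Against esterification of a hindered phenol this cut has two advantages. The ester oxygen is a furan oxygen whose position is fixed when the ring is made. And 17 contains no ester between the rings, so it is robust through all the carbon–carbon bond-forming steps. The forward reaction must cleave two tetrasubstituted enol-ether double bonds oxidatively in the presence of six benzyl groups, passing through bis-ozonide 18.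

**17 from 16 from 15 from 12 and 14.** The ring A furan is taken apart in three moves: the C3–CH3 bond (Suzuki–Miyaura methylation of iodide 16); the O1–C2 and C3–I bonds (iodocyclisation of diarylalkyne 15 with loss of the benzyl group from the attacking oxygen); and the sp–sp2 bond (Sonogashira coupling of alkyne 12 with iodide 14). The neighbouring option, coupling and annulating a free ortho-iodophenol, would give a 3-unsubstituted furan that needs a separate C3 functionalisation. With both oxygens benzylated, only the one ortho to the alkyne can close, and the ring closure itself leaves the iodine at C3 that serves as the handle for the methyl group.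

**12 from 11 from 10 from 9 from 8 and 4.** The ring B furan is built by the same three-step sequence from iodoarene 8 and arylacetylene 4. The formyl group of 8 is a spectator throughout and becomes the terminal alkyne of 12 by Ohira–Bestmann homologation of 11. This makes the assembly iterative: each cycle adds one ring and ends in a group ready for the next coupling.

**14 from 13 from 8; 8 from 6 from 5 and 7.** One iodoarene serves rings A and B. Aldehyde 8 is oxidised to acid 13 and benzylated with 7 to 14 for ring A. 8 itself comes from the catalogue phenol 5, 3-(benzyloxy)-4-hydroxybenzaldehyde. The C–I bond is made by iodination to 6, which can only occur ortho to the free hydroxyl, and the O–benzyl bond by alkylation with 7. Because 5 already carries a benzyl group on the oxygen that ends as a flanking hydroxyl, no ether has to be cleaved and only one benzyl group is added. The iodine is necessarily ortho to the oxygen that becomes the depside oxygen, which fixes the para attachment of both links.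

**4 from 3 from 2 from 1.** Ring C is the catalogue compound tri-O-benzylgallic acid 1, already carrying its three benzyl ethers. It is taken to the aldehyde oxidation level (reduction to 2, oxidation to 3) and homologated by one carbon to 4.

## Roads not taken

**Alternative 1:** The cut goes through ring B itself (C2–C3 and C5–C6). 1,3-Bis(benzyloxy)propan-2-one A1 would condense twice, under strong alkoxide base, with vinamidinium salt A2, whose central carbon already carries the carbonyl esterified to the ring A phenol. The product is the ring A–ring B depside A3, with the ring B 4-hydroxyl as its only free phenol.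
- Merits: one step forms two carbon–carbon bonds and a ring; the oxygen pattern of ring B arrives complete; the single free phenol is exactly the one needed next. It needs no peroxides and no late change of oxidation level, and would probably be shorter than the chosen route.
- Weak points: the base needed to enolise A1 meets an activated aryl ester in A2 and in A3. The ester of A2 must itself be made by acylating the flanked 4-hydroxyl of a gallate, and ring C must still be attached by a second such acylation.
- Comparison: this road is better in step count and in the mildness of its end game. The chosen plan sets against it that neither ester is made by acylation and that no base touches the molecule once an ester exists.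

**Alternative 2:** The cut removes all six flanking hydroxyls at once. Hexakis(pinacolboronate) A4 would be oxidised in one operation by a neutral peroxide-type oxidant to A5, the target still carrying its benzyl ester and one benzyl ether on ring C.
- Merits: the skeleton is three simple 4-oxybenzoate units, only two protecting groups are carried, and the final hydrogenolysis is trivial. On paper it is the shortest route.
- Weak points: six carbon–boron bonds would have to be placed ortho to acyloxy or benzyloxy groups, against the steric preference of catalytic C–H borylation. The oxidation uses oxygen nucleophiles of the kind that cleave aryl esters, and it releases phenols on both sides of each depside link while those nucleophiles are present. A5 is almost the unprotected target, so every sensitive group is exposed during a six-fold reaction.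
- Comparison: it is better in protecting-group economy. The chosen plan sets against it that every oxygen position is fixed by the starting materials and that the flanking phenols appear only under acidic or neutral conditions.

**Alternative 3:** The cut goes through ring C (C1–C2 and C5–C6). 3,4-Bis(benzyloxy)furan A6 and aryl propiolate A7, the propiolic ester of the ring B phenol of a ring A–ring B depside, would undergo a Diels–Alder addition. Acid-mediated opening of the oxygen bridge would then give A8, in which ring C carries a free 5-hydroxyl.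
- Merits: a ring is built with its carbonyl already in the ester, the bridging oxygen becomes one of the target's hydroxyls, and no redox adjustment follows.
- Weak points: only ring C is addressed. The ring A–ring B ester and the propiolate ester must both be made by acylating flanked phenols. The direction in which the bridge opens decides between the 5-hydroxy and the 2-hydroxy isomer. An electron-rich dialkoxyfuran and an aryl propiolate are both sensitive to the acid the aromatisation needs.
- Comparison: it is likely shorter and more convergent for ring C. The chosen plan sets against it that both depside links are treated by one and the same reaction and that their position is not left to a selectivity.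

Key step: step 15

Assumption: once phenols flank a depside ester the acyl group can wander to the neighbouring oxygen if a phenoxide forms; every step after step 15 is therefore kept acidic or neutral, and 22 is taken as the kinetically defined para,para isomer.

## Route

Step 1
Reactants: 1 3,4,5-tris(benzyloxy)benzoic acid
Product: 2 [3,4,5-tris(benzyloxy)phenyl]methanol
Conditions: LiAlH4, THF, 0 °C to reflux; then H2O/aq. NaOH work-up
Reagents that add atoms: none
Why: Hydride reduction of the carboxylic acid to the primary alcohol; aryl benzyl ethers are inert to LiAlH4.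

Step 2
Reactants: 2 [3,4,5-tris(benzyloxy)phenyl]methanol
Product: 3 3,4,5-tris(benzyloxy)benzaldehyde
Conditions: MnO2 (activated), CH2Cl2, rt
Reagents that add atoms: none
Why: MnO2 oxidises benzylic alcohols selectively and stops at the aldehyde.

Step 3
Reactants: 3 3,4,5-tris(benzyloxy)benzaldehyde
Product: 4 1,2,3-tris(benzyloxy)-5-ethynylbenzene
Conditions: Ohira–Bestmann reagent, K2CO3, MeOH/THF, rt
Reagents that add atoms: dimethyl (1-diazo-2-oxopropyl)phosphonate, CC(=O)C(=[N+]=[N-])P(=O)(OC)OC
Why: Ohira–Bestmann (Seyferth–Gilbert) homologation; a non-enolisable aryl aldehyde gives the terminal alkyne under mild carbonate conditions.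

Step 4
Reactants: 5 3-(benzyloxy)-4-hydroxybenzaldehyde
Product: 6 3-(benzyloxy)-4-hydroxy-5-iodobenzaldehyde
Conditions: I2, KI, NaHCO3, THF/H2O, rt
Reagents that add atoms: iodine, II
Why: Electrophilic aromatic iodination of a phenol under hydrogencarbonate buffer, the reaction that turns vanillin into 5-iodovanillin; the para position is blocked by the formyl group and one ortho position by the benzyloxy group, so iodine can enter only at C5.

Step 5
Reactants: 6 3-(benzyloxy)-4-hydroxy-5-iodobenzaldehyde; 7 benzyl bromide
Product: 8 3,4-bis(benzyloxy)-5-iodobenzaldehyde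
Conditions: BnBr, K2CO3, DMF, 60 °C
Reagents that add atoms: none
Why: Williamson etherification of the acidic phenol para to the formyl group; one equivalent of benzyl bromide gives both ring oxygens the same protecting group.

Step 6
Reactants: 8 3,4-bis(benzyloxy)-5-iodobenzaldehyde; 4 1,2,3-tris(benzyloxy)-5-ethynylbenzene
Product: 9 3,4-bis(benzyloxy)-5-{[3,4,5-tris(benzyloxy)phenyl]ethynyl}benzaldehyde
Conditions: Pd(PPh3)2Cl2 (cat.), CuI (cat.), Et3N, THF, 45 °C, degassed
Reagents that add atoms: none
Why: Sonogashira coupling of an electron-poor aryl iodide with an arylacetylene; with no free phenol present the alkyne cannot close early to a 3-unsubstituted benzofuran.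

Step 7
Reactants: 9 3,4-bis(benzyloxy)-5-{[3,4,5-tris(benzyloxy)phenyl]ethynyl}benzaldehyde
Product: 10 7-(benzyloxy)-3-iodo-2-[3,4,5-tris(benzyloxy)phenyl]-1-benzofuran-5-carbaldehyde
Conditions: I2, CH2Cl2, rt, dark; aq. Na2S2O3
Reagents that add atoms: iodine, II
Why: Electrophilic 5-endo-dig iodocyclisation of an ortho-alkynylaryl ether: the ortho benzyloxy oxygen opens the iodonium ion at the alkyne carbon bearing the electron-rich trialkoxyphenyl group, and iodide removes the benzyl group from the oxonium ion. Only the oxygen ortho to the alkyne can reach it, so the second benzyl ether survives as the 7-substituent.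

Step 8
Reactants: 10 7-(benzyloxy)-3-iodo-2-[3,4,5-tris(benzyloxy)phenyl]-1-benzofuran-5-carbaldehyde
Product: 11 7-(benzyloxy)-3-methyl-2-[3,4,5-tris(benzyloxy)phenyl]-1-benzofuran-5-carbaldehyde
Conditions: trimethylboroxine, Pd(dppf)Cl2 (cat.), K2CO3, 1,4-dioxane, 100 °C
Reagents that add atoms: trimethylboroxine, CB1OB(C)OB(C)O1
Why: Suzuki–Miyaura methylation of a 3-iodobenzofuran; the aldehyde and benzyl ethers tolerate the carbonate base.

Step 9
Reactants: 11 7-(benzyloxy)-3-methyl-2-[3,4,5-tris(benzyloxy)phenyl]-1-benzofuran-5-carbaldehyde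
Product: 12 7-(benzyloxy)-5-ethynyl-3-methyl-2-[3,4,5-tris(benzyloxy)phenyl]-1-benzofuran
Conditions: Ohira–Bestmann reagent, K2CO3, MeOH/THF, rt
Reagents that add atoms: dimethyl (1-diazo-2-oxopropyl)phosphonate, CC(=O)C(=[N+]=[N-])P(=O)(OC)OC
Why: Ohira–Bestmann homologation of the aryl aldehyde to the terminal alkyne needed for the second annulation.

Step 10
Reactants: 8 3,4-bis(benzyloxy)-5-iodobenzaldehyde
Product: 13 3,4-bis(benzyloxy)-5-iodobenzoic acid
Conditions: NaClO2, NaH2PO4, 2-methyl-2-butene, t-BuOH/THF/H2O, rt
Reagents that add atoms: sodium chlorite, [Na+].[O-]Cl=O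
Why: Pinnick oxidation of the aldehyde to the acid; the alkene scavenges hypochlorous acid, and the aryl iodide and benzyl ethers are inert.

Step 11
Reactants: 13 3,4-bis(benzyloxy)-5-iodobenzoic acid; 7 benzyl bromide
Product: 14 benzyl 3,4-bis(benzyloxy)-5-iodobenzoate
Conditions: BnBr, K2CO3, DMF, rt
Reagents that add atoms: none
Why: O-alkylation of the carboxylate; the benzyl ester will leave in the final hydrogenolysis together with the ethers.

Step 12
Reactants: 12 7-(benzyloxy)-5-ethynyl-3-methyl-2-[3,4,5-tris(benzyloxy)phenyl]-1-benzofuran; 14 benzyl 3,4-bis(benzyloxy)-5-iodobenzoate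
Product: 15 benzyl 3,4-bis(benzyloxy)-5-({7-(benzyloxy)-3-methyl-2-[3,4,5-tris(benzyloxy)phenyl]-1-benzofuran-5-yl}ethynyl)benzoate
Conditions: Pd(PPh3)2Cl2 (cat.), CuI (cat.), Et3N, THF, 45 °C, degassed
Reagents that add atoms: none
Why: Sonogashira coupling as in step 6; the benzyl ester and the existing benzofuran are spectators.

Step 13
Reactants: 15 benzyl 3,4-bis(benzyloxy)-5-({7-(benzyloxy)-3-methyl-2-[3,4,5-tris(benzyloxy)phenyl]-1-benzofuran-5-yl}ethynyl)benzoate
Product: 16 benzyl 7-(benzyloxy)-2-{7-(benzyloxy)-3-methyl-2-[3,4,5-tris(benzyloxy)phenyl]-1-benzofuran-5-yl}-3-iodo-1-benzofuran-5-carboxylate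
Conditions: I2, CH2Cl2, rt, dark; aq. Na2S2O3
Reagents that add atoms: iodine, II
Why: Second debenzylative 5-endo-dig iodocyclisation; the attacked alkyne carbon carries a benzofuran-5-yl group whose furan oxygen is para, and the fully substituted first furan has no position open to iodine.

Step 14
Reactants: 16 benzyl 7-(benzyloxy)-2-{7-(benzyloxy)-3-methyl-2-[3,4,5-tris(benzyloxy)phenyl]-1-benzofuran-5-yl}-3-iodo-1-benzofuran-5-carboxylate
Product: 17 benzyl 7-(benzyloxy)-2-{7-(benzyloxy)-3-methyl-2-[3,4,5-tris(benzyloxy)phenyl]-1-benzofuran-5-yl}-3-methyl-1-benzofuran-5-carboxylate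
Conditions: trimethylboroxine, Pd(dppf)Cl2 (cat.), K2CO3, 1,4-dioxane, 100 °C
Reagents that add atoms: trimethylboroxine, CB1OB(C)OB(C)O1
Why: Suzuki–Miyaura methylation as in step 8; with little water present the benzyl ester should survive the carbonate.

Step 15
Reactants: 17 benzyl 7-(benzyloxy)-2-{7-(benzyloxy)-3-methyl-2-[3,4,5-tris(benzyloxy)phenyl]-1-benzofuran-5-yl}-3-methyl-1-benzofuran-5-carboxylate
Product: 19 benzyl 3-acetyl-4-{[3-acetyl-5-(benzyloxy)-4-{[3,4,5-tris(benzyloxy)benzoyl]oxy}benzoyl]oxy}-5-(benzyloxy)benzoate, via bis-ozonide 18 (not isolated)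
Conditions: O3, CH2Cl2, −78 °C (Sudan red 7B end point); then PPh3, −78 °C to rt
Reagents that add atoms: ozone, [O-][O+]=O
Why: Ozone adds as a 1,3-dipole to each furan C2=C3 bond, a tetrasubstituted, oxygen- and aryl-substituted enol-ether double bond and the most electron-rich site in 17. Each primary ozonide cycloreverts so that C2 becomes an ester carbonyl still bound to the ring oxygen and C3 a carbonyl oxide, which re-adds to the tethered ester carbonyl to give the bridged 1,2,4-trioxolane of 18. PPh3 then takes one oxygen from each ozonide and leaves the aryl ester and the acetyl group of 19. The closest known reaction type is the ozonolysis of 2,3-disubstituted benzofurans to 2-acylphenyl esters. No ring is closed (two furan rings are opened) and no stereocentre is formed. The selectivity needed is furan double bond over benzylic C–H bonds, benzyl ether oxygens and the trialkoxy ring C; the enol-ether character of the furans, the low temperature and stopping at the indicator end point should secure it. The 3-methyl groups make C3 emerge as a ketone, which the next step requires.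

Step 16
Reactants: 19 benzyl 3-acetyl-4-{[3-acetyl-5-(benzyloxy)-4-{[3,4,5-tris(benzyloxy)benzoyl]oxy}benzoyl]oxy}-5-(benzyloxy)benzoate
Product: 20 benzyl 3-(acetyloxy)-4-{[3-(acetyloxy)-5-(benzyloxy)-4-{[3,4,5-tris(benzyloxy)benzoyl]oxy}benzoyl]oxy}-5-(benzyloxy)benzoate
Conditions: mCPBA, TFA, CH2Cl2, 0 °C to rt, dark
Reagents that add atoms: 3-chloroperbenzoic acid, O=C(OO)c1cccc(Cl)c1
Why: Baeyer–Villiger oxidation of two aryl methyl ketones; in the Criegee intermediate the aryl group migrates in preference to methyl even on an electron-poor ring, and TFA supplies the acid catalysis such a ring needs. The aryl esters and benzyl ethers are not nucleophilic enough to compete for the peracid.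

Step 17
Reactants: 20 benzyl 3-(acetyloxy)-4-{[3-(acetyloxy)-5-(benzyloxy)-4-{[3,4,5-tris(benzyloxy)benzoyl]oxy}benzoyl]oxy}-5-(benzyloxy)benzoate
Product: 21 benzyl 3-(benzyloxy)-4-{[3-(benzyloxy)-5-hydroxy-4-{[3,4,5-tris(benzyloxy)benzoyl]oxy}benzoyl]oxy}-5-hydroxybenzoate
Conditions: HCl (dilute), MeOH/CH2Cl2, 0 °C to rt
Reagents that add atoms: none
Why: Acid-catalysed transesterification removes the small acetyl groups much faster than the conjugated aroyl esters, whose aryloxy side is flanked on both sides. The phenols stay un-ionised, so the phenoxide-driven 1,2-acyl shift is not triggered.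

Step 18
Reactants: 21 benzyl 3-(benzyloxy)-4-{[3-(benzyloxy)-5-hydroxy-4-{[3,4,5-tris(benzyloxy)benzoyl]oxy}benzoyl]oxy}-5-hydroxybenzoate
Product: 22 3,5-dihydroxy-4-{[3,5-dihydroxy-4-(3,4,5-trihydroxybenzoyloxy)benzoyl]oxy}benzoic acid
Conditions: H2 (1 atm), Pd/C, THF/EtOAc, rt
Reagents that add atoms: none
Why: Hydrogenolysis of five aryl benzyl ethers and the benzyl ester over Pd/C in a neutral aprotic medium; aryl esters are inert to these conditions, and no base or alcohol is present to cleave or shift the depside links.

## Compound list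

1 | 3,4,5-tris(benzyloxy)benzoic acid | O=C(O)c1cc(OCc2ccccc2)c(OCc2ccccc2)c(OCc2ccccc2)c1 | starting material
2 | [3,4,5-tris(benzyloxy)phenyl]methanol | OCc1cc(OCc2ccccc2)c(OCc2ccccc2)c(OCc2ccccc2)c1 | intermediate
3 | 3,4,5-tris(benzyloxy)benzaldehyde | O=Cc1cc(OCc2ccccc2)c(OCc2ccccc2)c(OCc2ccccc2)c1 | intermediate
4 | 1,2,3-tris(benzyloxy)-5-ethynylbenzene | C#Cc1cc(OCc2ccccc2)c(OCc2ccccc2)c(OCc2ccccc2)c1 | intermediate
5 | 3-(benzyloxy)-4-hydroxybenzaldehyde | O=Cc1ccc(O)c(OCc2ccccc2)c1 | starting material
6 | 3-(benzyloxy)-4-hydroxy-5-iodobenzaldehyde | O=Cc1cc(I)c(O)c(OCc2ccccc2)c1 | intermediate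
7 | benzyl bromide | BrCc1ccccc1 | starting material
8 | 3,4-bis(benzyloxy)-5-iodobenzaldehyde | O=Cc1cc(I)c(OCc2ccccc2)c(OCc2ccccc2)c1 | intermediate
9 | 3,4-bis(benzyloxy)-5-{[3,4,5-tris(benzyloxy)phenyl]ethynyl}benzaldehyde | O=Cc1cc(C#Cc2cc(OCc3ccccc3)c(OCc3ccccc3)c(OCc3ccccc3)c2)c(OCc2ccccc2)c(OCc2ccccc2)c1 | intermediate
10 | 7-(benzyloxy)-3-iodo-2-[3,4,5-tris(benzyloxy)phenyl]-1-benzofuran-5-carbaldehyde | O=Cc1cc(OCc2ccccc2)c2oc(-c3cc(OCc4ccccc4)c(OCc4ccccc4)c(OCc4ccccc4)c3)c(I)c2c1 | intermediate
11 | 7-(benzyloxy)-3-methyl-2-[3,4,5-tris(benzyloxy)phenyl]-1-benzofuran-5-carbaldehyde | O=Cc1cc(OCc2ccccc2)c2oc(-c3cc(OCc4ccccc4)c(OCc4ccccc4)c(OCc4ccccc4)c3)c(C)c2c1 | intermediate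
12 | 7-(benzyloxy)-5-ethynyl-3-methyl-2-[3,4,5-tris(benzyloxy)phenyl]-1-benzofuran | C#Cc1cc(OCc2ccccc2)c2oc(-c3cc(OCc4ccccc4)c(OCc4ccccc4)c(OCc4ccccc4)c3)c(C)c2c1 | intermediate
13 | 3,4-bis(benzyloxy)-5-iodobenzoic acid | O=C(O)c1cc(I)c(OCc2ccccc2)c(OCc2ccccc2)c1 | intermediate
14 | benzyl 3,4-bis(benzyloxy)-5-iodobenzoate | O=C(OCc1ccccc1)c1cc(I)c(OCc2ccccc2)c(OCc2ccccc2)c1 | intermediate
15 | benzyl 3,4-bis(benzyloxy)-5-({7-(benzyloxy)-3-methyl-2-[3,4,5-tris(benzyloxy)phenyl]-1-benzofuran-5-yl}ethynyl)benzoate | O=C(OCc1ccccc1)c1cc(C#Cc2cc(OCc3ccccc3)c3oc(-c4cc(OCc5ccccc5)c(OCc5ccccc5)c(OCc5ccccc5)c4)c(C)c3c2)c(OCc2ccccc2)c(OCc2ccccc2)c1 | intermediate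
16 | benzyl 7-(benzyloxy)-2-{7-(benzyloxy)-3-methyl-2-[3,4,5-tris(benzyloxy)phenyl]-1-benzofuran-5-yl}-3-iodo-1-benzofuran-5-carboxylate | O=C(OCc1ccccc1)c1cc(OCc2ccccc2)c2oc(-c3cc(OCc4ccccc4)c4oc(-c5cc(OCc6ccccc6)c(OCc6ccccc6)c(OCc6ccccc6)c5)c(C)c4c3)c(I)c2c1 | intermediate
17 | benzyl 7-(benzyloxy)-2-{7-(benzyloxy)-3-methyl-2-[3,4,5-tris(benzyloxy)phenyl]-1-benzofuran-5-yl}-3-methyl-1-benzofuran-5-carboxylate | O=C(OCc1ccccc1)c1cc(OCc2ccccc2)c2oc(-c3cc(OCc4ccccc4)c4oc(-c5cc(OCc6ccccc6)c(OCc6ccccc6)c(OCc6ccccc6)c5)c(C)c4c3)c(C)c2c1 | intermediate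
18 | bis-ozonide of 17 (in each former furan, C2 and C3 are bridged by one ether oxygen and one peroxide unit) | O=C(OCc1ccccc1)c1cc(OCc2ccccc2)c2OC3(OOC(C)(O3)c2c1)c1cc(OCc2ccccc2)c2OC3(OOC(C)(O3)c2c1)c1cc(OCc2ccccc2)c(OCc2ccccc2)c(OCc2ccccc2)c1 | intermediate (not isolated)
19 | benzyl 3-acetyl-4-{[3-acetyl-5-(benzyloxy)-4-{[3,4,5-tris(benzyloxy)benzoyl]oxy}benzoyl]oxy}-5-(benzyloxy)benzoate | O=C(OCc1ccccc1)c1cc(OCc2ccccc2)c(OC(=O)c2cc(OCc3ccccc3)c(OC(=O)c3cc(OCc4ccccc4)c(OCc4ccccc4)c(OCc4ccccc4)c3)c(C(C)=O)c2)c(C(C)=O)c1 | intermediate
20 | benzyl 3-(acetyloxy)-4-{[3-(acetyloxy)-5-(benzyloxy)-4-{[3,4,5-tris(benzyloxy)benzoyl]oxy}benzoyl]oxy}-5-(benzyloxy)benzoate | O=C(OCc1ccccc1)c1cc(OCc2ccccc2)c(OC(=O)c2cc(OCc3ccccc3)c(OC(=O)c3cc(OCc4ccccc4)c(OCc4ccccc4)c(OCc4ccccc4)c3)c(OC(C)=O)c2)c(OC(C)=O)c1 | intermediate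
21 | benzyl 3-(benzyloxy)-4-{[3-(benzyloxy)-5-hydroxy-4-{[3,4,5-tris(benzyloxy)benzoyl]oxy}benzoyl]oxy}-5-hydroxybenzoate | O=C(OCc1ccccc1)c1cc(OCc2ccccc2)c(OC(=O)c2cc(OCc3ccccc3)c(OC(=O)c3cc(OCc4ccccc4)c(OCc4ccccc4)c(OCc4ccccc4)c3)c(O)c2)c(O)c1 | intermediate
22 | 3,5-dihydroxy-4-{[3,5-dihydroxy-4-(3,4,5-trihydroxybenzoyloxy)benzoyl]oxy}benzoic acid | O=C(O)c1cc(O)c(OC(=O)c2cc(O)c(OC(=O)c3cc(O)c(O)c(O)c3)c(O)c2)c(O)c1 | target

## Step count and uncertain steps

Total: 18 steps. Longest linear sequence: 14 steps from 1 (steps 1–3, 6–9, 12–18).

**Step 15 (key step).** The second furan may be consumed more slowly than the first, which gives ozone time to oxidise benzylic C–H bonds of the benzyl ethers or to attack ring C. The carbonyl oxide may also escape into oligomeric peroxides instead of closing to the bridged ozonide, and such peroxides reduce poorly. Fallback: from 17, dye-sensitised photo-oxygenation (O2, tetraphenylporphyrin, visible light, CH2Cl2, −78 °C) should add singlet oxygen across each furan double bond to give the bis-dioxetane F1. On warming, its four-membered rings cleave to the same ester and acetyl carbonyl pairs, which returns the route at 19.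

**Step 16.** Aryl migration on these electron-poor, ortho-substituted rings may be slow. Long exposure to peracid and TFA could then lead to loss of a benzyl ether or to hydroxylation of ring C. Fallback: from 17, ozonolysis in CH2Cl2/MeOH should trap each carbonyl oxide as the bis(1-hydroperoxy-1-methoxyethyl) compound F2. Acylating its hydroperoxide groups (Ac2O, pyridine, DMAP cat., CH2Cl2, 0 °C) starts a Criegee rearrangement in which the aryl group shifts to oxygen, and collapse of the resulting orthoester gives the aryl acetates, rejoining the route at 20.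

**Step 17.** Once the 5-hydroxyl is free it may attack the neighbouring aroyl ester and move the acyl group (para to meta depside). Prolonged acid may also methanolyse a depside link or exchange the benzyl ester for a methyl ester. Fallback: from 20, lipase-catalysed alcoholysis (immobilised Candida antarctica lipase B, n-butanol, THF/t-BuOMe, 40 °C) removes acetyl groups through an acyl-enzyme under neutral conditions and does not accept the bulky aroyl esters. It returns at 21 and makes no compound outside the list (F0).

**Step 7.** Ring closure may be slow because the attacking ether oxygen is conjugated with the para formyl group. That leaves time for simple addition of iodine across the triple bond or for iodination of ring C. Fallback: from 6 and 4, Sonogashira coupling with the phenol of 6 left free (Pd(PPh3)2Cl2, CuI, Et3N, DMF, 60 °C, degassed) lets the hydroxyl ortho to iodine close onto the alkyne in the same flask. This gives 7-(benzyloxy)-2-[3,4,5-tris(benzyloxy)phenyl]-1-benzofuran-5-carbaldehyde F3, and electrophilic iodination at C3 with N-iodosuccinimide (MeCN, rt) returns the route at 10.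

**Step 18.** Acyl shift may occur on the catalyst surface or during isolation of the very polar product, and debenzylation may stall as partly deprotected material adsorbs on the carbon. Fallback: from 21, Lewis-acid debenzylation with BCl3 and pentamethylbenzene as cation scavenger (CH2Cl2, −78 °C) cleaves the aryl benzyl ethers and the benzyl ester without hydrogen or a metal surface. It returns at 22 and makes no compound outside the list (F0).

## Further compounds

F1 | step 15 | bis-dioxetane of 17 (in each former furan, C2 and C3 are joined by a peroxide bridge in a four-membered ring) | O=C(OCc1ccccc1)c1cc(OCc2ccccc2)c2OC3(OOC3(C)c2c1)c1cc(OCc2ccccc2)c2OC3(OOC3(C)c2c1)c1cc(OCc2ccccc2)c(OCc2ccccc2)c(OCc2ccccc2)c1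
F2 | step 16 | benzyl 3-(benzyloxy)-4-{[3-(benzyloxy)-5-(1-hydroperoxy-1-methoxyethyl)-4-{[3,4,5-tris(benzyloxy)benzoyl]oxy}benzoyl]oxy}-5-(1-hydroperoxy-1-methoxyethyl)benzoate | O=C(OCc1ccccc1)c1cc(OCc2ccccc2)c(OC(=O)c2cc(OCc3ccccc3)c(OC(=O)c3cc(OCc4ccccc4)c(OCc4ccccc4)c(OCc4ccccc4)c3)c(C(C)(OC)OO)c2)c(C(C)(OC)OO)c1
F0 | step 17 | none | none
F3 | step 7 | 7-(benzyloxy)-2-[3,4,5-tris(benzyloxy)phenyl]-1-benzofuran-5-carbaldehyde | O=Cc1cc(OCc2ccccc2)c2oc(-c3cc(OCc4ccccc4)c(OCc4ccccc4)c(OCc4ccccc4)c3)cc2c1
F0 | step 18 | none | none
A1 | alternative 1 | 1,3-bis(benzyloxy)propan-2-one | O=C(COCc1ccccc1)COCc1ccccc1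
A2 | alternative 1 | vinamidinium hexafluorophosphate with a [2,6-bis(benzyloxy)-4-(benzyloxycarbonyl)phenoxy]carbonyl group on its central carbon | CN(C)C=C(C=[N+](C)C)C(=O)Oc1c(OCc2ccccc2)cc(C(=O)OCc2ccccc2)cc1OCc1ccccc1.F[P-](F)(F)(F)(F)F
A3 | alternative 1 | benzyl 3,5-bis(benzyloxy)-4-{[3,5-bis(benzyloxy)-4-hydroxybenzoyl]oxy}benzoate | O=C(OCc1ccccc1)c1cc(OCc2ccccc2)c(OC(=O)c2cc(OCc3ccccc3)c(O)c(OCc3ccccc3)c2)c(OCc2ccccc2)c1
A4 | alternative 2 | benzyl 4-{[4-{[4-(benzyloxy)-3,5-bis(4,4,5,5-tetramethyl-1,3,2-dioxaborolan-2-yl)benzoyl]oxy}-3,5-bis(4,4,5,5-tetramethyl-1,3,2-dioxaborolan-2-yl)benzoyl]oxy}-3,5-bis(4,4,5,5-tetramethyl-1,3,2-dioxaborolan-2-yl)benzoate | O=C(OCc1ccccc1)c1cc(B2OC(C)(C)C(C)(C)O2)c(OC(=O)c2cc(B3OC(C)(C)C(C)(C)O3)c(OC(=O)c3cc(B4OC(C)(C)C(C)(C)O4)c(OCc4ccccc4)c(B4OC(C)(C)C(C)(C)O4)c3)c(B3OC(C)(C)C(C)(C)O3)c2)c(B2OC(C)(C)C(C)(C)O2)c1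
A5 | alternative 2 | benzyl 4-{[4-{[4-(benzyloxy)-3,5-dihydroxybenzoyl]oxy}-3,5-dihydroxybenzoyl]oxy}-3,5-dihydroxybenzoate | O=C(OCc1ccccc1)c1cc(O)c(OC(=O)c2cc(O)c(OC(=O)c3cc(O)c(OCc4ccccc4)c(O)c3)c(O)c2)c(O)c1
A6 | alternative 3 | 3,4-bis(benzyloxy)furan | c1occ(OCc2ccccc2)c1OCc1ccccc1
A7 | alternative 3 | benzyl 3,5-bis(benzyloxy)-4-{[3,5-bis(benzyloxy)-4-(prop-2-ynoyloxy)benzoyl]oxy}benzoate | C#CC(=O)Oc1c(OCc2ccccc2)cc(cc1OCc1ccccc1)C(=O)Oc1c(OCc2ccccc2)cc(cc1OCc1ccccc1)C(=O)OCc1ccccc1
A8 | alternative 3 | benzyl 3,5-bis(benzyloxy)-4-{[3,5-bis(benzyloxy)-4-{[3,4-bis(benzyloxy)-5-hydroxybenzoyl]oxy}benzoyl]oxy}benzoate | O=C(OCc1ccccc1)c1cc(OCc2ccccc2)c(OC(=O)c2cc(OCc3ccccc3)c(OC(=O)c3cc(O)c(OCc4ccccc4)c(OCc4ccccc4)c3)c(OCc3ccccc3)c2)c(OCc2ccccc2)c1
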